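Readings and results were computed from invented constants; noise was put on by code.

If every initiator you charge begins one chain, the average length at the end is the monomer in chains, as a fraction of the free monomer charged, divided by the loading. Any initiator wasted, say by the candidate step to spent initiator B, begins no chain and lengthens the average beyond that figure.

| setting | Friday's | Saturday's | gamma | epsilon |
|---|---|---|---|---|
| free monomer | 0.18 M | 0.18 M | 0.18 M | 0.18 M |
| initiator | 0.57 mol% | 2.1 mol% | 2.5 mol% | 0.8 mol% |
| remark | run made earlier | run made earlier |  |  |
| time |  |  | 2.0 h | 2.0 h |

| run | time / min | monomer in chains / % |
|---|---|---|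
| Friday's | 10.0 | 5.7 |
| Friday's | 15.0 | 10.2 |
| Friday's | 25.0 | 18.3 |
| Friday's | 40.0 | 29.3 |
| Friday's | 80.0 | 49.8 |
| Friday's | 120 | 60.1 |
| Saturday's | 20.0 | 39.3 |
| Saturday's | 40.0 | 65.8 |
| Saturday's | 60.0 | 77.1 |
| Saturday's | 80.0 | 82.5 |
| Saturday's | 90.0 | 85.1 |
| Saturday's | 120 | 87.9 |

(scatter of a reading: 0.5 percentage points)

1. which of the two ends with the longer chains by the average number of monomer units in a chain (chains begun, living or dead) ("neither" if they lie within 10%) (gamma / epsilon / neither)
2. average number of monomer units in a chain (chains begun, living or dead) at the end, gamma
3. average number of monomer units in a chain (chains begun, living or dead) at the end, epsilon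

Take the bound from below first. At 120 min, the asked time, Saturday's run stands at 87.9% and Friday's at 60.1%. Gamma carries more initiator than Saturday's run, so I put its monomer in chains at no less than Saturday's reading. That gives gamma 35.2: this is the floor length, monomer in chains over loading with every initiator counted as a chain. Epsilon's loading lies between those of the two runs, so Friday's reading gives it a floor length of 75.1.

Now the bound from above. Gamma's monomer in chains cannot pass the whole charge, and I cap epsilon's at Saturday's reading. The runs show no chain count, so I guess that at least 0.5 of the initiator begins chains. The ceilings are then 80.0 for gamma and 220 for epsilon.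

These brackets are wide, but the ratio is tighter. If both flasks share the same fraction of initiator that begins chains, which I assume because their free monomer charge is equal, the guess cancels. Epsilon then ends between 1.88 and 3.12 times gamma's length, beyond the margin of 10%.

The forecast, 45 for gamma and 108 for epsilon, lies inside both brackets : “Epsilon clearly ends longer.”

    free monomer + initiator → living end + monomer in chains (k = 0.00930 /M/s)
    free monomer + living end → monomer in chains + living end, rate k2*[living end]*[free monomer] (k = 0.240 /M/s)
    2 living end → dead end A (k = 0.0410 /M/s)
    initiator → spent initiator B (k = 3.00 × 10⁻⁴ /s)
    free monomer → uncatalysed product (k = 4.60 × 10⁻⁵ /s)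

The flasks give 45.4 for gamma and 104 for epsilon, so epsilon is longer, by a factor of 2.29. At the end of gamma, spent initiator B holds 20.6% of the initiator charged. Gamma's average 45.4 stands above its floor length 35.2, but that floor rests on Saturday's reading; gamma's own 89.3% of monomer in chains gives a floor length of 35.7, and this over the average reads 0.788, the initiator efficiency. Take the neighbour of epsilon charged with 0.072 M of free monomer: its 35.0% of monomer in chains gives a floor length of 43.7, its average is 65.8, and its efficiency reads 0.665.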